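The target is an ansa-macrolactam whose only ring is the 19-membered one containing the E-trisubstituted alkene C8(CH3)=C9H beside the C7 carbamate carbon. This 2-methyl-allylic oxygen motif is treated as a masked ring alkyne: the alkene is traced back to a C8≡C9 cycloalkyne with a free propargylic C7–OH, which is opened at the triple bond. Ring-closing alkyne metathesis of an open-chain anilide carrying two methyl-capped alkynes therefore forges C8≡C9 and the macrocycle in one operation, expelling but-2-yne; hydroxyl-directed trans-hydrostannation and C-methylation then unveil the alkene with defined geometry. The seco-diyne is assembled from a C1–C8 enamide and a C9–C15 aryl bromide by copper-catalysed N-arylation.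

Key step: step 19

Remark: locants C1–C15 follow the ansamycin convention (C1 amide carbonyl, C15 benzylic carbon, the m-phenylene unit bridging C15 and N); the CIP label of C7 becomes R in the stannane 36 only because tin raises the rank of C8, the spatial arrangement being unchanged.

Step 1
Reactants: 1 but-2-yn-1-ol
Product: 2 but-2-ynal
Conditions: activated MnO2, CH2Cl2, rt; filter; concentrate cold and use as a titrated solution
Reagents that add atoms: none
Why: Heterogeneous MnO2 oxidation is selective for propargylic alcohols and stops at the aldehyde, and keeping the volatile ynal in solution avoids losses.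

Step 2
Reactants: 2 but-2-ynal; 3 allyl methyl ether
Product: 5 (3S,4S)-3-methoxyhept-1-en-5-yn-4-ol, via methoxyallylborane 4 (not isolated)
Conditions: 3, s-BuLi, THF, −78 °C; (+)-Ipc2BOMe [from (−)-α-pinene]; BF3·OEt2; then 2, −78 °C; ethanolamine work-up
Reagents that add atoms: none
Why: Brown alkoxyallylboration through a closed chair (Zimmerman–Traxler) transition state, in which the Z geometry of the γ-methoxyallyl unit gives the syn C6/C7 relationship and the (−)-α-pinene-derived Ipc groups direct attack to the Re face of the ynal, should set both centres as (3S,4S).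

Step 3
Reactants: 5 (3S,4S)-3-methoxyhept-1-en-5-yn-4-ol
Product: 6 (3S,4S)-3-methoxy-4-(triethylsilyloxy)hept-1-en-5-yne
Conditions: TESCl, imidazole, CH2Cl2, 0 °C to rt
Reagents that add atoms: chlorotriethylsilane CC[Si](Cl)(CC)CC
Why: Routine silylation of a secondary alcohol; the TES ether is chosen because it can later be cleaved in the presence of secondary TBS and aryl TIPS ethers.

Step 4
Reactants: 7 diethyl methylmalonate; 8 iodoform
Product: 9 diethyl 2-(diiodomethyl)-2-methylmalonate
Conditions: NaH, Et2O, reflux; then CHI3, reflux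
Reagents that add atoms: none
Why: C-alkylation of the malonate enolate by iodoform (formally via diiodocarbene capture) is the established first stage of the β-iodomethacrylate synthesis.

Step 5
Reactants: 9 diethyl 2-(diiodomethyl)-2-methylmalonate
Product: 10 (E)-3-iodo-2-methylacrylic acid
Conditions: KOH, EtOH/H2O, reflux; then aq HCl
Reagents that add atoms: potassium hydroxide [K+].[OH-]
Why: Saponification followed by decarboxylative anti-elimination of iodide (Grob-type fragmentation) is known to give the E-iodoacrylic acid, the isomer with iodine trans to the carboxyl group.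

Step 6
Reactants: 10 (E)-3-iodo-2-methylacrylic acid
Product: 12 (E)-3-iodo-2-methylacrylamide, via acyl chloride 11 (not isolated)
Conditions: (COCl)2, cat. DMF, CH2Cl2, 0 °C to rt; concentrate; NH3 (0.5 M in dioxane), THF, 0 °C
Reagents that add atoms: ammonia N
Why: Acyl chloride formation and low-temperature ammonolysis (acyl substitution) are much faster than addition–elimination at the β-iodo carbon, so the E-alkenyl iodide should survive.

Step 7
Reactants: 6 (3S,4S)-3-methoxy-4-(triethylsilyloxy)hept-1-en-5-yne; 12 (E)-3-iodo-2-methylacrylamide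
Product: 14 (2E,6S,7S)-6-methoxy-2-methyl-7-(triethylsilyloxy)dec-2-en-8-ynamide, via alkylborane 13 (not isolated)
Conditions: 9-BBN dimer, THF, 0 °C to rt; then 12, [Pd(dppf)Cl2], AsPh3, aq Cs2CO3, DMF, rt
Reagents that add atoms: none
Why: 9-BBN hydroborates the terminal vinyl group anti-Markovnikov far faster than the internal alkyne, and the B-alkyl Suzuki–Miyaura coupling with the alkenyl iodide forms C3–C4 with retention of the E geometry while tolerating the primary amide.

Step 8
Reactants: 15 3-bromo-5-hydroxybenzaldehyde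
Product: 16 3-bromo-5-(triisopropylsilyloxy)benzaldehyde
Conditions: TIPSCl, imidazole, DMF, rt
Reagents that add atoms: chlorotriisopropylsilane CC(C)[Si](Cl)(C(C)C)C(C)C
Why: Phenol silylation; the bulky aryl TIPS ether should withstand the organometallic, basic and copper-catalysed steps that follow.

Step 9
Reactants: 16 3-bromo-5-(triisopropylsilyloxy)benzaldehyde; 17 cis-but-2-ene
Product: 19 (1R,2S)-1-[3-bromo-5-(triisopropylsilyloxy)phenyl]-2-methylbut-3-en-1-ol, via crotylborane 18 (not isolated)
Conditions: 17, KOtBu, n-BuLi, THF, −78 to −45 °C; (+)-Ipc2BOMe, −78 °C; BF3·OEt2; then 16, −78 °C; ethanolamine work-up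
Reagents that add atoms: none
Why: Brown crotylboration: the (Z)-crotylborane reacts through a chair transition state to give the syn C14/C15 pair, and the (−)-α-pinene-derived Ipc ligands direct attack to the Re face of the aryl aldehyde, which should set C15 as R and C14 as S.

Step 10
Reactants: 19 (1R,2S)-1-[3-bromo-5-(triisopropylsilyloxy)phenyl]-2-methylbut-3-en-1-ol
Product: 20 (1R,2S)-1-[3-bromo-5-(triisopropylsilyloxy)phenyl]-1-(tert-butyldimethylsilyloxy)-2-methylbut-3-ene
Conditions: TBSOTf, 2,6-lutidine, CH2Cl2, 0 °C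
Reagents that add atoms: tert-butyldimethylsilyl triflate CC(C)(C)[Si](C)(C)OS(=O)(=O)C(F)(F)F
Why: Silyl triflate silylation is the standard way to protect a hindered benzylic secondary alcohol and does not disturb the aryl bromide or aryl silyl ether.

Step 11
Reactants: 20 (1R,2S)-1-[3-bromo-5-(triisopropylsilyloxy)phenyl]-1-(tert-butyldimethylsilyloxy)-2-methylbut-3-ene
Product: 22 (3S,4R)-4-[3-bromo-5-(triisopropylsilyloxy)phenyl]-4-(tert-butyldimethylsilyloxy)-3-methylbutan-1-ol, via alkylborane 21 (not isolated)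
Conditions: 9-BBN dimer, THF, rt; then NaBO3·4H2O, H2O, rt
Reagents that add atoms: sodium perborate, Na2[B2(O2)2(OH)4]·6H2O (sold as NaBO3·4H2O) [Na+].[Na+].O[B-]1(O)OO[B-](O)(O)OO1.O.O.O.O.O.O
Why: Anti-Markovnikov hydroboration of the terminal alkene followed by mild perborate oxidation gives the C12 primary alcohol without exposing the aryl silyl ether to strongly basic peroxide.

Step 12
Reactants: 22 (3S,4R)-4-[3-bromo-5-(triisopropylsilyloxy)phenyl]-4-(tert-butyldimethylsilyloxy)-3-methylbutan-1-ol
Product: 23 (3S,4R)-4-[3-bromo-5-(triisopropylsilyloxy)phenyl]-4-(tert-butyldimethylsilyloxy)-3-methylbutanal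
Conditions: Dess–Martin periodinane, CH2Cl2, 0 °C to rt
Reagents that add atoms: none
Why: Dess–Martin oxidation stops at the aldehyde, and because the α-carbon (C13) is a CH2 group no stereocentre can epimerise.

Step 13
Reactants: 23 (3S,4R)-4-[3-bromo-5-(triisopropylsilyloxy)phenyl]-4-(tert-butyldimethylsilyloxy)-3-methylbutanal; 24 propyne
Product: 27 (2E,4S,6S,7R)-7-[3-bromo-5-(triisopropylsilyloxy)phenyl]-7-(tert-butyldimethylsilyloxy)-6-methylhept-2-en-4-ol, via propenylborane 25 (not isolated), via propenylzinc 26 (not isolated)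
Conditions: 24 (excess), Cy2BH (from BH3·SMe2 and cyclohexene), toluene/hexane, 0 °C; Me2Zn, −78 °C; (2R)-(+)-DAIB (5 mol%), then 23, −20 to 0 °C; aq NH4Cl
Reagents that add atoms: none
Why: Syn-hydroboration of propyne fixes the E-propenyl geometry, boron-to-zinc transmetalation retains it, and the amino-alcohol-catalysed alkenylzinc addition (the (2R)-ligand being the antipode of the one known to direct Si-face attack) should deliver the propenyl group to the Re face and set C12 as S under catalyst control.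

Step 14
Reactants: 27 (2E,4S,6S,7R)-7-[3-bromo-5-(triisopropylsilyloxy)phenyl]-7-(tert-butyldimethylsilyloxy)-6-methylhept-2-en-4-ol
Product: 28 (1S,3S,4R)-4-[3-bromo-5-(triisopropylsilyloxy)phenyl]-4-(tert-butyldimethylsilyloxy)-3-methyl-1-[(2S,3S)-3-methyloxiran-2-yl]butan-1-ol
Conditions: Ti(OiPr)4, L-(+)-DIPT, t-BuOOH, 4 Å MS, CH2Cl2, −20 °C
Reagents that add atoms: tert-butyl hydroperoxide CC(C)(C)OO
Why: Sharpless asymmetric epoxidation in the matched sense: with L-(+)-tartrate the (12S)-allylic alcohol is the fast-reacting antipode and gives the erythro (anti) trans-epoxy alcohol, which sets C10 and C11, while any C12 epimer reacts far more slowly and is left behind, upgrading C12.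

Step 15
Reactants: 28 (1S,3S,4R)-4-[3-bromo-5-(triisopropylsilyloxy)phenyl]-4-(tert-butyldimethylsilyloxy)-3-methyl-1-[(2S,3S)-3-methyloxiran-2-yl]butan-1-ol
Product: 29 (2R,3S)-2-{(1S,3S,4R)-4-[3-bromo-5-(triisopropylsilyloxy)phenyl]-4-(tert-butyldimethylsilyloxy)-1-methoxy-3-methylbutyl}-3-methyloxirane
Conditions: MeI (excess), NaH, THF, 0 °C to rt
Reagents that add atoms: iodomethane CI
Why: Williamson methylation with the electrophile present before the base traps the alkoxide faster than Payne rearrangement can occur and installs the C12 methoxy group (the change of the oxirane C2 label to R is a CIP effect only).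

Step 16
Reactants: 29 (2R,3S)-2-{(1S,3S,4R)-4-[3-bromo-5-(triisopropylsilyloxy)phenyl]-4-(tert-butyldimethylsilyloxy)-1-methoxy-3-methylbutyl}-3-methyloxirane; 24 propyne
Product: 31 (4S,5R,6S,8S,9R)-9-[3-bromo-5-(triisopropylsilyloxy)phenyl]-9-(tert-butyldimethylsilyloxy)-6-methoxy-4,8-dimethylnon-2-yn-5-ol, via propynyllithium 30 (not isolated)
Conditions: 24 (excess), n-BuLi, THF, −78 °C; BF3·OEt2; then 29, −78 °C
Reagents that add atoms: none
Why: BF3-mediated epoxide alkynylation (Yamaguchi–Hirao conditions) is an SN2 opening that should occur at the methyl-bearing C10, remote from the inductively deactivating and more hindered methoxy-bearing side, with inversion, giving the C10 (S) methyl centre and the free C11 hydroxyl; alkynyllithium does not exchange with the aryl bromide.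

Step 17
Reactants: 31 (4S,5R,6S,8S,9R)-9-[3-bromo-5-(triisopropylsilyloxy)phenyl]-9-(tert-butyldimethylsilyloxy)-6-methoxy-4,8-dimethylnon-2-yn-5-ol
Product: 32 (4S,5R,6S,8S,9R)-9-[3-bromo-5-(triisopropylsilyloxy)phenyl]-5,9-bis(tert-butyldimethylsilyloxy)-6-methoxy-4,8-dimethylnon-2-yne (east fragment C9–C15)
Conditions: TBSOTf, 2,6-lutidine, CH2Cl2, 0 °C to rt
Reagents that add atoms: tert-butyldimethylsilyl triflate CC(C)(C)[Si](C)(C)OS(=O)(=O)C(F)(F)F
Why: The silyl triflate is reactive enough to protect the hindered C11 alcohol flanked by two branched carbons.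

Step 18
Reactants: 14 (2E,6S,7S)-6-methoxy-2-methyl-7-(triethylsilyloxy)dec-2-en-8-ynamide; 32 east fragment C9–C15
Product: 33 seco-diyne anilide (amide nitrogen of 14 bonded to the aryl carbon of 32 that carried bromine; 6S,7S,10S,11R,12S,14S,15R)
Conditions: CuI (20 mol%), N,N′-dimethylethylenediamine, K2CO3, toluene, 100 °C
Reagents that add atoms: none
Why: Goldberg-type amidation, in which a diamine-ligated monovalent copper amidate activates the aryl bromide, couples primary amides cleanly and leaves the internal alkynes, silyl ethers and the E-enamide untouched under the weakly basic, non-polar conditions.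

Step 19
Reactants: 33 seco-diyne anilide
Product: 34 19-membered cycloalkyne lactam (C8≡C9; C7-OTES; C11-OTBS; C15-OTBS; aryl OTIPS; 6S,7S,10S,11R,12S,14S,15R)
Conditions: [Mo(≡CC6H4-4-OMe)(OSiPh3)3] (15 mol%), 5 Å MS, toluene (2 mM), 80 °C
Reagents that add atoms: none
Why: The molybdenum alkylidyne adds to one methyl-capped alkyne in a [2+2] fashion to give a metallacyclobutadiene whose cycloreversion leaves the alkylidyne on the substrate chain; this engages the second alkyne intramolecularly, and a second cycloaddition/cycloreversion releases the cycloalkyne while the capping unit leaves as but-2-yne, which the 5 Å sieves absorb to drive the equilibrium. The closest known reaction type is ring-closing alkyne metathesis of methyl-capped diynes to macrocyclic alkynes with silanolate-ligated molybdenum alkylidynes, including substrates with propargylic silyl ethers and α-branching. The single ring formed, the 19-membered ansa-lactam, is closed end-to-end between C8 and C9, giving an endocyclic triple bond that a ring of this size holds without strain. No stereocentre is created and none is touched, because the catalyst is neither basic nor acidic enough to disturb the C7 and C10 centres flanking the alkynes. The step needs ring closure over oligomerisation and chemoselectivity for the two alkynes: high dilution with removal of but-2-yne secures the former, helped by the turn imposed by the m-phenylene anilide and the planar enamide, and the indifference of the alkylidyne to the C2=C3 alkene, the silyl ethers, the arene and the hindered anilide N–H secures the latter.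

Step 20
Reactants: 34 19-membered cycloalkyne lactam
Product: 35 macrocyclic propargylic alcohol (free C7-OH; C8≡C9; 6S,7S,10S,11R,12S,14S,15R)
Conditions: PPTS, MeOH/CH2Cl2, 0 °C to rt
Reagents that add atoms: none
Why: Mild acid-catalysed methanolysis cleaves the TES ether selectively, the secondary TBS ethers and the aryl TIPS ether being far slower to solvolyse.

Step 21
Reactants: 35 macrocyclic propargylic alcohol
Product: 36 macrocyclic (8Z)-8-tributylstannyl allylic alcohol (Sn on C8 and H on C9 trans; C7 and C10 trans; 6S,7R,10S,11R,12S,14S,15R by CIP)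
Conditions: Bu3SnH, [Cp*RuCl]4 (5 mol%), CH2Cl2, rt
Reagents that add atoms: tributyltin hydride CCCC[SnH](CCCC)CCCC
Why: In hydroxyl-directed ruthenium-catalysed trans-hydrostannation the free C7–OH hydrogen-bonds to the Ru–Cl unit, which steers tin to the proximal carbon C8 and delivers H and Sn to opposite faces of the alkyne, so C7 and C10 should end up trans across the new double bond.

Step 22
Reactants: 36 macrocyclic (8Z)-8-tributylstannyl allylic alcohol
Product: 37 macrocyclic (8E)-8-methyl allylic alcohol (free C7-OH; 6S,7S,10S,11R,12S,14S,15R)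
Conditions: MeI, [Pd(PPh3)4], Cu(O2C-2-thienyl) (CuTC), [NBu4][Ph2PO2], DMF, rt
Reagents that add atoms: iodomethane CI
Why: Copper-assisted methyl-Stille coupling (tin-to-copper-to-palladium transmetalation with phosphinate as tin scavenger) replaces the stannyl group by methyl with retention, giving the E-configured C8(CH3)=C9H unit without base that could alkylate N–H or O–H.

Step 23
Reactants: 37 macrocyclic (8E)-8-methyl allylic alcohol
Product: 39 tris-silylated C7 carbamate (C7-OC(O)NH2; C11-OTBS; C15-OTBS; aryl OTIPS), via trichloroacetyl carbamate 38 (not isolated)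
Conditions: Cl3CC(O)NCO, CH2Cl2, 0 °C; then neutral Al2O3 (moist), rt
Reagents that add atoms: trichloroacetyl isocyanate O=C=NC(=O)C(Cl)(Cl)Cl
Why: The highly electrophilic acyl isocyanate adds to the only free hydroxyl (C7) much faster than to the anilide N–H, and the trichloroacetyl group is then hydrolysed on alumina under neutral conditions that leave the silyl ethers in place.

Step 24
Reactants: 39 tris-silylated C7 carbamate
Product: 40 target CNP0309815.1
Conditions: HF·pyridine, pyridine, THF, 0 °C to rt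
Reagents that add atoms: none
Why: Buffered HF cleaves the two secondary TBS ethers and the aryl TIPS ether in one global desilylation while the primary carbamate, the enamide and the benzylic and allylic C–O bonds are stable under these weakly acidic conditions.

Compound list
1 | but-2-yn-1-ol | CC#CCO | starting material
2 | but-2-ynal | CC#CC=O | intermediate
3 | allyl methyl ether | COCC=C | starting material
4 | (Z)-(3-methoxyallyl)diisopinocampheylborane, Ipc groups from (−)-α-pinene | CO/C=C\CB([C@H]1C[C@H]2C[C@@H]([C@@H]1C)C2(C)C)[C@H]1C[C@H]2C[C@@H]([C@@H]1C)C2(C)C | intermediate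
5 | (3S,4S)-3-methoxyhept-1-en-5-yn-4-ol | C=C[C@H](OC)[C@@H](O)C#CC | intermediate
6 | (3S,4S)-3-methoxy-4-(triethylsilyloxy)hept-1-en-5-yne | C=C[C@H](OC)[C@@H](O[Si](CC)(CC)CC)C#CC | intermediate
7 | diethyl methylmalonate | CCOC(=O)C(C)C(=O)OCC | starting material
8 | iodoform | IC(I)I | starting material
9 | diethyl 2-(diiodomethyl)-2-methylmalonate | CCOC(=O)C(C)(C(I)I)C(=O)OCC | intermediate
10 | (E)-3-iodo-2-methylacrylic acid | OC(=O)/C(C)=C/I | intermediate
11 | (E)-3-iodo-2-methylacryloyl chloride | ClC(=O)/C(C)=C/I | intermediate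
12 | (E)-3-iodo-2-methylacrylamide | NC(=O)/C(C)=C/I | intermediate
13 | 9-[(3S,4S)-3-methoxy-4-(triethylsilyloxy)hept-5-yn-1-yl]-9-borabicyclo[3.3.1]nonane | B1(C2CCCC1CCC2)CC[C@H](OC)[C@@H](O[Si](CC)(CC)CC)C#CC | intermediate
14 | (2E,6S,7S)-6-methoxy-2-methyl-7-(triethylsilyloxy)dec-2-en-8-ynamide (west fragment C1–C8) | NC(=O)/C(C)=C/CC[C@H](OC)[C@@H](O[Si](CC)(CC)CC)C#CC | intermediate
15 | 3-bromo-5-hydroxybenzaldehyde | O=Cc1cc(O)cc(Br)c1 | starting material
16 | 3-bromo-5-(triisopropylsilyloxy)benzaldehyde | O=Cc1cc(O[Si](C(C)C)(C(C)C)C(C)C)cc(Br)c1 | intermediate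
17 | cis-but-2-ene | C/C=C\C | starting material
18 | (Z)-but-2-enyldiisopinocampheylborane, Ipc groups from (−)-α-pinene | C/C=C\CB([C@H]1C[C@H]2C[C@@H]([C@@H]1C)C2(C)C)[C@H]1C[C@H]2C[C@@H]([C@@H]1C)C2(C)C | intermediate
19 | (1R,2S)-1-[3-bromo-5-(triisopropylsilyloxy)phenyl]-2-methylbut-3-en-1-ol | C=C[C@H](C)[C@@H](O)c1cc(Br)cc(O[Si](C(C)C)(C(C)C)C(C)C)c1 | intermediate
20 | (1R,2S)-1-[3-bromo-5-(triisopropylsilyloxy)phenyl]-1-(tert-butyldimethylsilyloxy)-2-methylbut-3-ene | C=C[C@H](C)[C@@H](O[Si](C)(C)C(C)(C)C)c1cc(Br)cc(O[Si](C(C)C)(C(C)C)C(C)C)c1 | intermediate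
21 | 9-BBN adduct of 20 at the terminal carbon (C12) | B1(C2CCCC1CCC2)CC[C@H](C)[C@@H](O[Si](C)(C)C(C)(C)C)c3cc(Br)cc(O[Si](C(C)C)(C(C)C)C(C)C)c3 | intermediate
22 | (3S,4R)-4-[3-bromo-5-(triisopropylsilyloxy)phenyl]-4-(tert-butyldimethylsilyloxy)-3-methylbutan-1-ol | OCC[C@H](C)[C@@H](O[Si](C)(C)C(C)(C)C)c1cc(Br)cc(O[Si](C(C)C)(C(C)C)C(C)C)c1 | intermediate
23 | (3S,4R)-4-[3-bromo-5-(triisopropylsilyloxy)phenyl]-4-(tert-butyldimethylsilyloxy)-3-methylbutanal | O=CC[C@H](C)[C@@H](O[Si](C)(C)C(C)(C)C)c1cc(Br)cc(O[Si](C(C)C)(C(C)C)C(C)C)c1 | intermediate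
24 | propyne | CC#C | starting material
25 | (E)-dicyclohexyl(prop-1-enyl)borane | C/C=C/B(C1CCCCC1)C1CCCCC1 | intermediate
26 | (E)-methyl(prop-1-enyl)zinc | C/C=C/[Zn]C | intermediate
27 | (2E,4S,6S,7R)-7-[3-bromo-5-(triisopropylsilyloxy)phenyl]-7-(tert-butyldimethylsilyloxy)-6-methylhept-2-en-4-ol | C/C=C/[C@@H](O)C[C@H](C)[C@@H](O[Si](C)(C)C(C)(C)C)c1cc(Br)cc(O[Si](C(C)C)(C(C)C)C(C)C)c1 | intermediate
28 | (1S,3S,4R)-4-[3-bromo-5-(triisopropylsilyloxy)phenyl]-4-(tert-butyldimethylsilyloxy)-3-methyl-1-[(2S,3S)-3-methyloxiran-2-yl]butan-1-ol | C[C@@H]1O[C@H]1[C@@H](O)C[C@H](C)[C@@H](O[Si](C)(C)C(C)(C)C)c2cc(Br)cc(O[Si](C(C)C)(C(C)C)C(C)C)c2 | intermediate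
29 | (2R,3S)-2-{(1S,3S,4R)-4-[3-bromo-5-(triisopropylsilyloxy)phenyl]-4-(tert-butyldimethylsilyloxy)-1-methoxy-3-methylbutyl}-3-methyloxirane | C[C@@H]1O[C@H]1[C@@H](OC)C[C@H](C)[C@@H](O[Si](C)(C)C(C)(C)C)c2cc(Br)cc(O[Si](C(C)C)(C(C)C)C(C)C)c2 | intermediate
30 | prop-1-ynyllithium | [Li]C#CC | intermediate
31 | (4S,5R,6S,8S,9R)-9-[3-bromo-5-(triisopropylsilyloxy)phenyl]-9-(tert-butyldimethylsilyloxy)-6-methoxy-4,8-dimethylnon-2-yn-5-ol | CC#C[C@H](C)[C@@H](O)[C@@H](OC)C[C@H](C)[C@@H](O[Si](C)(C)C(C)(C)C)c1cc(Br)cc(O[Si](C(C)C)(C(C)C)C(C)C)c1 | intermediate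
32 | (4S,5R,6S,8S,9R)-9-[3-bromo-5-(triisopropylsilyloxy)phenyl]-5,9-bis(tert-butyldimethylsilyloxy)-6-methoxy-4,8-dimethylnon-2-yne (east fragment C9–C15) | CC#C[C@H](C)[C@@H](O[Si](C)(C)C(C)(C)C)[C@@H](OC)C[C@H](C)[C@@H](O[Si](C)(C)C(C)(C)C)c1cc(Br)cc(O[Si](C(C)C)(C(C)C)C(C)C)c1 | intermediate
33 | seco-diyne anilide (6S,7S,10S,11R,12S,14S,15R) | CC#C[C@H](C)[C@@H](O[Si](C)(C)C(C)(C)C)[C@@H](OC)C[C@H](C)[C@@H](O[Si](C)(C)C(C)(C)C)c1cc(O[Si](C(C)C)(C(C)C)C(C)C)cc(NC(=O)/C(C)=C/CC[C@H](OC)[C@@H](O[Si](CC)(CC)CC)C#CC)c1 | intermediate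
34 | 19-membered cycloalkyne lactam, C7-OTES (6S,7S,10S,11R,12S,14S,15R) | CO[C@H]1C[C@H](C)[C@@H](O[Si](C)(C)C(C)(C)C)c2cc(O[Si](C(C)C)(C(C)C)C(C)C)cc(c2)NC(=O)/C(C)=C/CC[C@H](OC)[C@@H](O[Si](CC)(CC)CC)C#C[C@H](C)[C@H]1O[Si](C)(C)C(C)(C)C | intermediate
35 | macrocyclic propargylic alcohol, free C7-OH (6S,7S,10S,11R,12S,14S,15R) | CO[C@H]1C[C@H](C)[C@@H](O[Si](C)(C)C(C)(C)C)c2cc(O[Si](C(C)C)(C(C)C)C(C)C)cc(c2)NC(=O)/C(C)=C/CC[C@H](OC)[C@@H](O)C#C[C@H](C)[C@H]1O[Si](C)(C)C(C)(C)C | intermediate
36 | macrocyclic (8Z)-8-tributylstannyl allylic alcohol (6S,7R,10S,11R,12S,14S,15R by CIP) | CO[C@H]1C[C@H](C)[C@@H](O[Si](C)(C)C(C)(C)C)c2cc(O[Si](C(C)C)(C(C)C)C(C)C)cc(c2)NC(=O)/C(C)=C/CC[C@H](OC)[C@@H](O)/C([Sn](CCCC)(CCCC)CCCC)=C/[C@H](C)[C@H]1O[Si](C)(C)C(C)(C)C | intermediate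
37 | macrocyclic (8E)-8-methyl allylic alcohol (6S,7S,10S,11R,12S,14S,15R) | CO[C@H]1C[C@H](C)[C@@H](O[Si](C)(C)C(C)(C)C)c2cc(O[Si](C(C)C)(C(C)C)C(C)C)cc(c2)NC(=O)/C(C)=C/CC[C@H](OC)[C@@H](O)/C(C)=C/[C@H](C)[C@H]1O[Si](C)(C)C(C)(C)C | intermediate
38 | C7 N-(trichloroacetyl)carbamate of 37 | CO[C@H]1C[C@H](C)[C@@H](O[Si](C)(C)C(C)(C)C)c2cc(O[Si](C(C)C)(C(C)C)C(C)C)cc(c2)NC(=O)/C(C)=C/CC[C@H](OC)[C@@H](OC(=O)NC(=O)C(Cl)(Cl)Cl)/C(C)=C/[C@H](C)[C@H]1O[Si](C)(C)C(C)(C)C | intermediate
39 | tris-silylated C7 carbamate (C11-OTBS, C15-OTBS, aryl OTIPS) | CO[C@H]1C[C@H](C)[C@@H](O[Si](C)(C)C(C)(C)C)c2cc(O[Si](C(C)C)(C(C)C)C(C)C)cc(c2)NC(=O)/C(C)=C/CC[C@H](OC)[C@@H](OC(N)=O)/C(C)=C/[C@H](C)[C@H]1O[Si](C)(C)C(C)(C)C | intermediate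
40 | CNP0309815.1 (6S,7S,8E,10S,11R,12S,14S,15R; 2E) | CO[C@H]1C[C@H](C)[C@@H](O)c2cc(O)cc(c2)NC(=O)/C(C)=C/CC[C@H](OC)[C@@H](OC(N)=O)/C(C)=C/[C@H](C)[C@H]1O | target

Total step count: 24. Longest linear sequence: 17 steps (from 15 through steps 8–24 to 40).

Steps most likely to fail

Step 19. The catalyst may be deactivated by the anilide N–H, or the two α-branched alkynes may turn over so slowly that oligomerisation competes with ring closure. The fallback forms C8≡C9 before any N–H is present and closes the ring at nitrogen instead. It sets out from 32 and 6: cross-metathesis of 32 with an excess of the small alkyne 6 (same molybdenum alkylidyne, 5 Å MS, toluene; the terminal alkene of 6 is inert to the alkylidyne) should give the C4–C15 enyne aryl bromide F1. 9-BBN then adds to its vinyl group to give the B-alkyl borane F2 (not isolated), which is coupled with iodide 12 under the conditions of step 7, the alkenyl iodide reacting in preference to the aryl bromide, to give the seco bromo amide F3. Intramolecular copper-catalysed N-arylation of F3 (CuI, N,N′-dimethylethylenediamine, K2CO3, toluene, high dilution, 100 °C) closes the 19-membered lactam and returns to the route at 34.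

Step 22. Protodestannation may outrun transmetalation at the hindered, hydroxyl-flanked C8–Sn bond, giving the unmethylated alkene. The fallback sets out from 36: iododestannation with retention (I2, CH2Cl2, 0 °C) should give the macrocyclic (8Z)-8-iodo allylic alcohol F4, and Negishi methylation (MeZnCl in excess, [Pd(PPh3)4], THF, rt) then installs the methyl group through the reversed polarity and returns to the route at 37.

Step 13. Facial selectivity of the propenyl transfer may be poor, and double hydroboration of propyne or competing methyl transfer may erode the reagent. The fallback sets out from 23 and relies on resolution instead of asymmetric addition: (E)-prop-1-enyllithium (from (E)-1-bromoprop-1-ene and t-BuLi, Et2O, −78 °C) is added without induction, giving 27 together with its C12 epimer, the (2E,4R,6S,7R)-allylic alcohol F5. The mixture is then submitted to the conditions of step 14 with about 0.6 equivalents of t-BuOOH (Sharpless kinetic resolution), under which only 27 should be epoxidised, so the route is rejoined at 28 and unreacted F5 is separated.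

Further compounds
F1 | step 19 | C4–C15 enyne aryl bromide (vinyl C4=C5, C6-OMe, C7-OTES, C8≡C9, east part as in 32; 6S,7S,10S,11R,12S,14S,15R) | C=C[C@H](OC)[C@@H](O[Si](CC)(CC)CC)C#C[C@H](C)[C@@H](O[Si](C)(C)C(C)(C)C)[C@@H](OC)C[C@H](C)[C@@H](O[Si](C)(C)C(C)(C)C)c1cc(Br)cc(O[Si](C(C)C)(C(C)C)C(C)C)c1
F2 | step 19 | 9-BBN adduct of F1 at C4 | B1(C2CCCC1CCC2)CC[C@H](OC)[C@@H](O[Si](CC)(CC)CC)C#C[C@H](C)[C@@H](O[Si](C)(C)C(C)(C)C)[C@@H](OC)C[C@H](C)[C@@H](O[Si](C)(C)C(C)(C)C)c3cc(Br)cc(O[Si](C(C)C)(C(C)C)C(C)C)c3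
F3 | step 19 | seco bromo amide (primary C1 amide, C8≡C9 in place, aryl bromide; 6S,7S,10S,11R,12S,14S,15R) | NC(=O)/C(C)=C/CC[C@H](OC)[C@@H](O[Si](CC)(CC)CC)C#C[C@H](C)[C@@H](O[Si](C)(C)C(C)(C)C)[C@@H](OC)C[C@H](C)[C@@H](O[Si](C)(C)C(C)(C)C)c1cc(Br)cc(O[Si](C(C)C)(C(C)C)C(C)C)c1
F4 | step 22 | macrocyclic (8Z)-8-iodo allylic alcohol (6S,7R,10S,11R,12S,14S,15R by CIP) | CO[C@H]1C[C@H](C)[C@@H](O[Si](C)(C)C(C)(C)C)c2cc(O[Si](C(C)C)(C(C)C)C(C)C)cc(c2)NC(=O)/C(C)=C/CC[C@H](OC)[C@@H](O)/C(I)=C/[C@H](C)[C@H]1O[Si](C)(C)C(C)(C)C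
F5 | step 13 | (2E,4R,6S,7R)-7-[3-bromo-5-(triisopropylsilyloxy)phenyl]-7-(tert-butyldimethylsilyloxy)-6-methylhept-2-en-4-ol | C/C=C/[C@H](O)C[C@H](C)[C@@H](O[Si](C)(C)C(C)(C)C)c1cc(Br)cc(O[Si](C(C)C)(C(C)C)C(C)C)c1
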